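Take the amounts before any fit, and read the flat part of a run by hand.

| setting | epsilon | zeta | Saturday's | Friday's | Monday's | Wednesday's |
|---|---|---|---|---|---|---|
| starting material | 1.6 M | 1.6 M | 2.4 M | 2.4 M | 2.4 M | 2.4 M |
| temperature | 42 °C | 92 °C | 50 °C | 110 °C | 80 °C | 20 °C |
| remark | run made earlier | run made earlier |  |  |  |  |
| time |  |  | 2.5 h | 2.5 h | 2.5 h | 2.5 h |

epsilon run (percent of the starting material charged)

| time / h | target / % | starting material / % |
|---|---|---|
| 0.200 | 0.6 | 28.5 |
| 0.667 | 5.3 | 25.2 |
| 1.33 | 10.0 | 20.4 |
| 2.00 | 11.4 | 16.2 |
| 2.50 | 13.0 | 14.4 |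

zeta run (percent of the starting material charged)

| time / min | target / % | starting material / % |
|---|---|---|
| 1.50 | 30.9 | 13.2 |
| 5.00 | 42.7 | 1.5 |
| 10.0 | 42.2 | 0 |
| 15.0 | 42.6 | 0.2 |
| 20.0 | 43.4 | 0.3 |

(readings scatter by 0.5 percentage points)



- which flask leads in amount of target, in percent of the starting material charged ("all alike" within 1.5 percentage points) (Saturday's / Friday's / Monday's / Wednesday's / all alike)
- how much target is there at the end, in percent of the starting material charged: Saturday's
- how much target is there at the end, in percent of the starting material charged: Friday's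
- how much target is there at the end, in percent of the starting material charged: Monday's
- how much target is there at the end, in percent of the starting material charged: Wednesday's

Start with the zeta run: from 5.00 min on, target stays flat near 42.7%. Call target over the rest of the charge the plateau odds, so zeta gives 0.746.

But the epsilon run shows no plateau, so take target plus starting material as a stand-in. That sum averages 29.0%, which gives odds of 0.408, lower than in the hotter run.

So draw the logarithm of the odds straight against inverse temperature. The slope times R gives 11.5 kJ mol⁻¹; call this the plateau heat, an apparent van 't Hoff slope of the odds, since one of its two points is a stand-in.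

Now reckon Friday's yourself: its odds come to 0.892, so target stands at 47.1%, assuming the untested larger charge changes little.

But a plateau counts only if the flask reaches it, so put that answer back. Between its first two readings, the starting material in zeta halves in about 1.12 min, far less than Friday's 2.5 h, and Friday's is the hottest flask. So commit to Friday's leading.

The forecast names Friday's and gives 26%, 46%, 40% and 1% for Saturday's, Friday's, Monday's and Wednesday's: “a fast, dead-ending loss takes a share first, and it takes less when hot”. For Friday's, my figure stands 1.1 percentage points above it.

The flasks give 19.8%, 50.4%, 36.3% and 0.468% in that order, and Friday's leads.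

    intermediate A → intermediate B (k = 0.00130 s⁻¹, Ea = 97.0 kJ mol⁻¹)
    target ⇌ isomer of the product (K = 3.20, k = 0.00150 s⁻¹, Ea = 88.0 kJ mol⁻¹, ΔH = −23.0 kJ mol⁻¹)
    starting material ⇌ dormant form (K = 1.90, k = 0.0170 s⁻¹, Ea = 88.0 kJ mol⁻¹, ΔH = −14.0 kJ mol⁻¹)
    starting material + intermediate B → side product (k = 0.00110 M⁻¹ s⁻¹, Ea = 84.0 kJ mol⁻¹)
    starting material → intermediate A (k = 6.40 × 10⁻⁴ s⁻¹, Ea = 90.0 kJ mol⁻¹)
    intermediate B → target (k = 0.00940 s⁻¹, Ea = 91.0 kJ mol⁻¹)
    (constants at 50 °C)

At the end of Friday's, the slowest mode has a half-life of 0.177 min against a run of 2.5 h. Left for 25.0 h, Friday's still holds 50.4% target, so the plateau heat's 47.1% fell 3.3 points short.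

Run Friday's charge at 85 °C: the plateau heat gives odds of 0.693, so 40.9% target. The computed flask holds 38.8%.

The readings come from a simulation on assumed constants; the scatter is artificial.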